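## Analysis of the target

Target 20 is an isoflavone: a chromen-4-one (rings A and C) that carries a 4-hydroxyphenyl ring B on C3 and a hydrogen on C2. Ring A is fully substituted, with a methoxy group on C5, a (2S)-2-hydroxy-3-methylbutyl chain on C6, a free hydroxyl on C7 and a 3-methylbut-2-enyl (prenyl) group on C8. The only stereocenter is C2'' of the C6 chain, a secondary carbinol between the benzylic CH2 (C1'') and an isopropyl group. It has no stereochemical partner, so only its absolute configuration (S) has to be secured and then kept. The sensitive groups are the prenyl double bond beside the C7 hydroxyl (acid closes a dihydropyran ring; electrophiles and oxidants attack it) and C2 of ring C, where bases open the pyranone. The C5 methyl ether lies peri to the C4 carbonyl and is the easiest aryl ether to cleave, so the other phenols cannot be carried as methyl ethers. The difficulty is regiochemical: ring A carries six substituents in a fixed order, the two resorcinol oxygens end up differently (O7 free, O1 in ring C), and C6, C8 and C4a each lie between two oxygens and have to be addressed one by one. The strategy rests on one feature: ring C needs only C2 and C3 (with ring B) placed between the C4 carbonyl carbon and O1. If C4 is present as a formyl group on C4a and O1 as a free hydroxyl on C8a, ring A is a salicylaldehyde whose hydroxyl can hold a rhodium catalyst next to the formyl C–H bond.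

## Retrosynthetic reasoning

Target 20 is traced back to its bis(methoxymethyl) ether 19 by cutting the two O–CH2 acetal bonds on O7 and O4'. One acid-labile group for both phenols allows a single final operation and leaves the C5 methyl ether alone. The forward step has to cleave two aryl acetals with acid mild enough that the freed C7 hydroxyl does not add to the prenyl double bond.

Compound 19 is traced back to the doubly silylated chromone 18 by cutting the C2–Si bond and the O–Si bond on C2''. The silicon on C2 is a traceless steering group for the ring-forming step and the silyl ether covers the carbinol during the organolithium chemistry. Both Si bonds fall to fluoride in one operation.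

Chromone 18 is cut at O1–C2 and C3–C4 into salicylaldehyde 13 and aryl(silyl)alkyne 17. This cut removes ring C and the ring B attachment in one convergent step. It leaves a ring A fragment whose substitution can be set entirely by directed metalation, and an alkyne that takes two steps to make. Cuts at C4–C4a or C2–C3 would call for strongly acidic or basic ring closures that the prenyl group or ring C tolerate poorly. The forward reaction has to cleave the formyl C–H bond next to the free hydroxyl, insert the alkyne with the aryl-bearing carbon on C4, and close the C–O bond oxidatively without a chemical oxidant.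

Alkyne 17 is cut at its aryl–alkynyl bond into aryl iodide 15 and ethynyltrimethylsilane 16, and 15 comes from 4-iodophenol 14 by acetal formation. The forward coupling must leave the silyl group on the alkyne.

Salicylaldehyde 13 is traced back to the bis(methoxymethyl) ether 12 by cutting the O–CH2 bond on the oxygen ortho to the formyl group. This is where the two resorcinol oxygens are told apart: both start as the same acetal, and only the one beside the aldehyde can be reached through a chelate. The gain is that a symmetrical, cheap starting material can be used.

Aldehyde 12 is cut at the C4a–CHO bond to the pentasubstituted arene 9. Only one ring hydrogen is left in 9, so the formylation has no regiochemical question. It is placed after the other two C–C bond formations because an aldehyde would not survive the aryllithium steps.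

Silyl ether 9 comes from alcohol 8, and 8 is cut at the C6–C1'' bond into arene 5 and (R)-2-isopropyloxirane 6. The aryl anion attacks the unsubstituted oxirane carbon, so the C2'' stereocenter is carried in from 6 and never becomes a reacting centre. The forward step must metalate one of two equivalent ring positions and open the oxirane at its CH2 end.

Arene 5 is cut at the C8–CH2 bond into the bis(methoxymethyl) ether 2 and 1-bromo-3-methylbut-2-ene 3. The carbon between the two acetal oxygens is the most readily metalated site of 2, so the prenyl group goes in first. After that the two remaining ring positions are equivalent and no isomer problem arises. Compound 2 is the double acetal of 5-methoxyresorcinol 1.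

## Alternatives that were turned down

Alternative 1: The C6 chain is cut at C6–C1'' and C2''–C3'' into the aryl bromide A1 (2-bromo-1-methoxy-3,5-bis(methoxymethoxy)-4-(3-methylbut-2-enyl)benzene), vinylboronic acid pinacol ester A2 and isopropyllithium A3. In the forward step A2 and A3 form a boron ate complex. An arylpalladium species from A1, Pd(OAc)2 and a chiral ferrocenyl bisphosphine (NaOTf takes up the halide) binds the vinyl group and triggers 1,2-migration of isopropyl from boron to carbon. This makes both C–C bonds and the C2'' stereocenter under ligand control and gives boronic ester A4, whose stereoretentive oxidation would lead to alcohol 8. In its favour, the chain is built from the simplest achiral pieces, either enantiomer is open by choice of ligand, and no Lewis acid meets the acetals; on these points it is as strong as or stronger than the chosen route. Against it, A1 is an electron-rich bromide flanked by two ortho oxygen substituents, so oxidative addition is slow and the arylpalladium unit is crowded. A secondary alkyl migrating group together with such an aryl partner lies at the edge of what this coupling handles with high selectivity. A1 also requires an electrophilic bromination beside the prenyl double bond, and that double bond can compete for palladium. It takes three steps (bromination, coupling, oxidation) to reach 8, and it leaves ring C unsolved. The chosen route reaches 8 from 5 in one step, takes the stereocenter from 6 at full enantiomeric purity, and spends its key step on ring C.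

Alternative 2: The C2''–O bond is cut, so the stereocenter arises late by face-selective oxygen transfer to the C6 prenyl group of the assembled isoflavone A5 (5-methoxy-7-(methoxymethoxy)-3-[4-(methoxymethoxy)phenyl]-6-(3-methylbut-2-enyl)-8-(trimethylsilyl)chromen-4-one). In the forward step the L-fructose-derived Shi ketone with KHSO5 epoxidises the trisubstituted double bond to oxirane A6; the oxirane is opened reductively later and the C8 silyl group is exchanged for prenyl. In its favour, trisubstituted alkenes are the best substrates for this catalyst, both side chains come from the same C5 halide, and no aryllithium has to open an epoxide at a crowded ring; here it is stronger than the chosen route. Against it, the later reduction must deliver hydride to the tertiary C3'' and break the C3''–O bond while keeping C2''–O, which needs Lewis acid assistance. That invites hydride or alkyl shifts to a carbonyl compound and capture of the cation by the neighbouring C7 acetal oxygen. C8 must be blocked by silicon so that only one prenyl group is oxidised, and the late silicon-to-prenyl exchange costs several steps on a complex isoflavone. Dioxiranes also attack the C2–C3 double bond of chromones, and the enantiomeric purity is set by a catalytic step. The chosen route has no regiochemical question at the oxirane, no second prenyl group to distinguish, and is shorter.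

Alternative 3: Ring C is cut at C4–C4a. In the forward step trifluoroacetic anhydride with trifluoroacetic acid turns the acrylic acid A7 ((2Z)-3-{3-acetoxy-4-[(2S)-2-acetoxy-3-methylbutyl]-2-bromo-5-methoxyphenoxy}-2-(4-acetoxyphenyl)prop-2-enoic acid) into a mixed anhydride, whose acyl carbon attacks the last free ring carbon and gives chromone A8. In its favour, ring B on C3 and the hydrogen on C2 are fixed in the substrate, so there is no insertion regiochemistry, and no metal or electrochemical equipment is needed; on these points it is stronger than the chosen route. Against it, the strongly acidic acylating medium excludes the prenyl group, the acetals and the silyl ether. This forces a bromine placeholder on C8, acetate protection, and a late palladium-catalysed prenylation between two oxygen substituents with a linear versus branched question. The acetoxy and bromo groups lower the nucleophilicity of ring A. A7 needs O-vinylation of a hindered phenol with control of the double-bond geometry, since only the Z isomer can close. The final acetate hydrolysis uses base, which threatens ring C. The chosen route carries the prenyl group through and ends with two deprotections.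

Key step: step 9

Assumption: (R)-2-isopropyloxirane 6 ((R)-1,2-epoxy-3-methylbutane) is taken as a purchasable building block of high enantiomeric purity; C1'', C2'' and C3'' denote the C6 chain counted from the ring.

## Route

Step 1
Reactants: 1 5-methoxyresorcinol
Product: 2 1-methoxy-3,5-bis(methoxymethoxy)benzene
Conditions: NaH, MOMCl, DMF, 0 °C to rt
Reagents that add atoms: chloromethyl methyl ether, COCCl
Why: Williamson-type O-alkylation of both phenoxides by the reactive α-chloro ether; the two acetals later direct all ring metalations, and one of them is the removable cover of the future O1.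

Step 2
Reactants: 2; 3 1-bromo-3-methylbut-2-ene
Product: 5 5-methoxy-1,3-bis(methoxymethoxy)-2-(3-methylbut-2-enyl)benzene, via aryllithium 4 (not isolated)
Conditions: n-BuLi, THF, 0 °C; then 3, −78 °C to rt
Reagents that add atoms: none
Why: Directed ortho-metalation removes the hydrogen between the two methoxymethoxy groups, because both acetal oxygens bind lithium and direct more strongly than the methoxy group; aryllithium 4 is then alkylated at the primary carbon of the allylic bromide in the SN2 sense.

Step 3
Reactants: 5; 6 (R)-2-isopropyloxirane
Product: 8 (2S)-1-[6-methoxy-2,4-bis(methoxymethoxy)-3-(3-methylbut-2-enyl)phenyl]-3-methylbutan-2-ol, via aryllithium 7 (not isolated)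
Conditions: n-BuLi, THF, 0 °C; then 6, BF3·OEt2, −78 °C; aq. NaHCO3
Reagents that add atoms: none
Why: A second directed ortho-metalation at one of the two equivalent hydrogens between the methoxy and a methoxymethoxy group gives 7, which opens the BF3-activated oxirane at its unsubstituted CH2 carbon (Lewis acid-promoted SN2 epoxide opening by an organolithium; no amine additive, so BF3 is not sequestered). C2'' is not a reacting carbon, so the configuration of 6 is carried over unchanged; the descriptor changes from R to S only because the aryl-CH2 group ranks below isopropyl.

Step 4
Reactants: 8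
Product: 9 tert-butyl{[(2S)-1-[6-methoxy-2,4-bis(methoxymethoxy)-3-(3-methylbut-2-enyl)phenyl]-3-methylbutan-2-yl]oxy}dimethylsilane
Conditions: TBSOTf, 2,6-lutidine, CH2Cl2, −78 to 0 °C
Reagents that add atoms: tert-butyldimethylsilyl trifluoromethanesulfonate, CC(C)(C)[Si](C)(C)OS(=O)(=O)C(F)(F)F
Why: O-Silylation of a hindered secondary alcohol by a silyl triflate with a hindered pyridine base; the aryl acetals and the alkene should be inert at low temperature, and the hydroxyl is masked before the third metalation.

Step 5
Reactants: 9
Product: 12 3-[(2S)-2-(tert-butyldimethylsilyloxy)-3-methylbutyl]-2-methoxy-4,6-bis(methoxymethoxy)-5-(3-methylbut-2-enyl)benzaldehyde, via aryllithium 10 (not isolated), via lithium hemiaminalate 11 (not isolated)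
Conditions: n-BuLi, TMEDA, THF, 0 °C; then DMF, 0 °C to rt; aq. NH4Cl
Reagents that add atoms: N,N-dimethylformamide, CN(C)C=O
Why: The single remaining ring hydrogen lies between the methoxy and a methoxymethoxy group, so directed ortho-metalation gives 10 without a regiochemical choice; addition to the formamide gives the tetrahedral adduct 11, which is stable until hydrolysis releases the aldehyde (Bouveault formylation).

Step 6
Reactants: 12
Product: 13 3-[(2S)-2-(tert-butyldimethylsilyloxy)-3-methylbutyl]-6-hydroxy-2-methoxy-4-(methoxymethoxy)-5-(3-methylbut-2-enyl)benzaldehyde
Conditions: MgBr2·OEt2, Et2O/CH2Cl2, 0 °C to rt; aq. NH4Cl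
Reagents that add atoms: none
Why: Chelation-controlled acetal cleavage: divalent magnesium bridges the formyl oxygen and the ortho aryl oxygen, weakens that O–CH2 bond, and bromide takes the methoxymethyl group. The acetal para to the aldehyde has no chelating partner, and the methyl ether and the silyl ether should not react with this mild Lewis acid.

Step 7
Reactants: 14 4-iodophenol
Product: 15 1-iodo-4-(methoxymethoxy)benzene
Conditions: NaH, MOMCl, THF/DMF, 0 °C to rt
Reagents that add atoms: chloromethyl methyl ether, COCCl
Why: Williamson-type O-alkylation of the phenoxide; the acetal matches the protecting group on O7, so both fall in the last step.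

Step 8
Reactants: 15; 16 ethynyltrimethylsilane
Product: 17 trimethyl{[4-(methoxymethoxy)phenyl]ethynyl}silane
Conditions: PdCl2(PPh3)2 (2 mol %), CuI (4 mol %), Et3N, THF, rt
Reagents that add atoms: none
Why: Sonogashira coupling: oxidative addition of the aryl iodide to zerovalent palladium, transmetalation from the copper acetylide and reductive elimination; the silyl group stays on the other alkyne terminus under these amine conditions.

Step 9
Reactants: 13; 17
Product: 18 6-[(2S)-2-(tert-butyldimethylsilyloxy)-3-methylbutyl]-5-methoxy-7-(methoxymethoxy)-3-[4-(methoxymethoxy)phenyl]-8-(3-methylbut-2-enyl)-2-(trimethylsilyl)chromen-4-one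
Conditions: [Cp*RhCl2]2 (2.5 mol %), NaOPiv (1 equiv), t-AmOH/H2O (3:1), 80 °C, undivided cell, graphite-felt anode, Pt cathode, constant current 2 mA, N2
Reagents that add atoms: none
Why: Pivalate exchange on [Cp*RhCl2]2 gives a trivalent rhodium carboxylate that binds the phenoxide of 13 and cleaves the neighbouring formyl C–H bond by concerted metalation–deprotonation, giving a five-membered acyl rhodacycle. Alkyne 17 inserts into the Rh–acyl bond to a seven-membered oxarhodacycle, and C–O reductive elimination, eased by anodic oxidation of the metallacycle, joins O1 to C2; the monovalent rhodium released is returned to the trivalent state at the anode while protons are reduced to H2 at the cathode, so no chemical oxidant is present. The closest known reaction type is the rhodium-catalysed oxidative annulation of salicylaldehydes with internal alkynes to chromones, run with copper oxidants or electrochemically. Ring C closes as a formal [4+2] annulation (O1, C8a, C4a and C4 from 13, C3 and C2 from 17), the last bond being made by reductive elimination from the metallacycle and not by a nucleophilic cyclisation. No stereocenter is formed, and C2'' is remote from the reacting atoms in a medium that is neither acidic nor strongly basic. Two selectivities are needed: the site of C–H cleavage is fixed because the only free hydroxyl is the one ortho to the aldehyde, and the insertion must put the aryl-bearing alkyne carbon on C4, for which the substrate offers the silyl group, which prefers the metal-bound carbon both for its bulk next to the doubly ortho-substituted aroyl unit and because silicon stabilises an adjacent carbon–metal bond. The prenyl alkene, the acetals and the silyl ether should be inert, and a low current density keeps the electron-rich ring A from direct anodic oxidation.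

Step 10
Reactants: 18
Product: 19 6-[(2S)-2-hydroxy-3-methylbutyl]-5-methoxy-7-(methoxymethoxy)-3-[4-(methoxymethoxy)phenyl]-8-(3-methylbut-2-enyl)chromen-4-one
Conditions: Bu4NF·3H2O, THF, 0 °C to rt
Reagents that add atoms: none
Why: Fluoride attacks both silicon atoms: the C2–Si bond of the vinylogous ester breaks to an sp2 carbanion stabilised by the ring oxygen and is protonated by the water of hydration (protodesilylation), and the silyl ether gives the alcohol; aryl methoxymethyl ethers are inert to fluoride, and any silyl ether that survived would still fall in step 11.

Step 11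
Reactants: 19
Product: 20 7-hydroxy-6-[(2S)-2-hydroxy-3-methylbutyl]-3-(4-hydroxyphenyl)-5-methoxy-8-(3-methylbut-2-enyl)chromen-4-one
Conditions: aq. HCl (2 M), MeOH, rt
Reagents that add atoms: none
Why: Acid-catalysed transacetalisation of both aryl methoxymethyl ethers to methanol; dilute acid at room temperature should stay below the threshold for addition of the C7 hydroxyl to the prenyl double bond, and the C5 methyl ether and the carbinol stereocenter have no pathway for change under these conditions.

## Compound list

1 | 5-methoxyresorcinol | COc1cc(O)cc(O)c1 | starting material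
2 | 1-methoxy-3,5-bis(methoxymethoxy)benzene | COCOc1cc(OC)cc(OCOC)c1 | intermediate
3 | 1-bromo-3-methylbut-2-ene | CC(C)=CCBr | starting material
4 | [4-methoxy-2,6-bis(methoxymethoxy)phenyl]lithium | [Li]c1c(OCOC)cc(OC)cc1OCOC | intermediate
5 | 5-methoxy-1,3-bis(methoxymethoxy)-2-(3-methylbut-2-enyl)benzene | COCOc1cc(OC)cc(OCOC)c1CC=C(C)C | intermediate
6 | (R)-2-isopropyloxirane | CC(C)[C@@H]1CO1 | starting material
7 | [6-methoxy-2,4-bis(methoxymethoxy)-3-(3-methylbut-2-enyl)phenyl]lithium | [Li]c1c(OC)cc(OCOC)c(CC=C(C)C)c1OCOC | intermediate
8 | (2S)-1-[6-methoxy-2,4-bis(methoxymethoxy)-3-(3-methylbut-2-enyl)phenyl]-3-methylbutan-2-ol | COc1cc(OCOC)c(CC=C(C)C)c(OCOC)c1C[C@H](O)C(C)C | intermediate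
9 | tert-butyl{[(2S)-1-[6-methoxy-2,4-bis(methoxymethoxy)-3-(3-methylbut-2-enyl)phenyl]-3-methylbutan-2-yl]oxy}dimethylsilane | COc1cc(OCOC)c(CC=C(C)C)c(OCOC)c1C[C@H](O[Si](C)(C)C(C)(C)C)C(C)C | intermediate
10 | {3-[(2S)-2-(tert-butyldimethylsilyloxy)-3-methylbutyl]-2-methoxy-4,6-bis(methoxymethoxy)-5-(3-methylbut-2-enyl)phenyl}lithium | [Li]c1c(OC)c(C[C@H](O[Si](C)(C)C(C)(C)C)C(C)C)c(OCOC)c(CC=C(C)C)c1OCOC | intermediate
11 | lithium (dimethylamino){3-[(2S)-2-(tert-butyldimethylsilyloxy)-3-methylbutyl]-2-methoxy-4,6-bis(methoxymethoxy)-5-(3-methylbut-2-enyl)phenyl}methanolate (both epimers at the aminal carbon) | [Li]OC(N(C)C)c1c(OC)c(C[C@H](O[Si](C)(C)C(C)(C)C)C(C)C)c(OCOC)c(CC=C(C)C)c1OCOC | intermediate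
12 | 3-[(2S)-2-(tert-butyldimethylsilyloxy)-3-methylbutyl]-2-methoxy-4,6-bis(methoxymethoxy)-5-(3-methylbut-2-enyl)benzaldehyde | COc1c(C[C@H](O[Si](C)(C)C(C)(C)C)C(C)C)c(OCOC)c(CC=C(C)C)c(OCOC)c1C=O | intermediate
13 | 3-[(2S)-2-(tert-butyldimethylsilyloxy)-3-methylbutyl]-6-hydroxy-2-methoxy-4-(methoxymethoxy)-5-(3-methylbut-2-enyl)benzaldehyde | COc1c(C[C@H](O[Si](C)(C)C(C)(C)C)C(C)C)c(OCOC)c(CC=C(C)C)c(O)c1C=O | intermediate
14 | 4-iodophenol | Oc1ccc(I)cc1 | starting material
15 | 1-iodo-4-(methoxymethoxy)benzene | COCOc1ccc(I)cc1 | intermediate
16 | ethynyltrimethylsilane | C#C[Si](C)(C)C | starting material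
17 | trimethyl{[4-(methoxymethoxy)phenyl]ethynyl}silane | C[Si](C)(C)C#Cc1ccc(OCOC)cc1 | intermediate
18 | 6-[(2S)-2-(tert-butyldimethylsilyloxy)-3-methylbutyl]-5-methoxy-7-(methoxymethoxy)-3-[4-(methoxymethoxy)phenyl]-8-(3-methylbut-2-enyl)-2-(trimethylsilyl)chromen-4-one | COc1c(C[C@H](O[Si](C)(C)C(C)(C)C)C(C)C)c(OCOC)c(CC=C(C)C)c2oc([Si](C)(C)C)c(-c3ccc(OCOC)cc3)c(=O)c12 | intermediate
19 | 6-[(2S)-2-hydroxy-3-methylbutyl]-5-methoxy-7-(methoxymethoxy)-3-[4-(methoxymethoxy)phenyl]-8-(3-methylbut-2-enyl)chromen-4-one | COc1c(C[C@H](O)C(C)C)c(OCOC)c(CC=C(C)C)c2occ(-c3ccc(OCOC)cc3)c(=O)c12 | intermediate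
20 | 7-hydroxy-6-[(2S)-2-hydroxy-3-methylbutyl]-3-(4-hydroxyphenyl)-5-methoxy-8-(3-methylbut-2-enyl)chromen-4-one | COc1c(C[C@H](O)C(C)C)c(O)c(CC=C(C)C)c2occ(-c3ccc(O)cc3)c(=O)c12 | target

## Step count and least certain steps

Total: 11 steps. Longest linear sequence: 9 steps (steps 1 to 6 and 9 to 11, from 1); the alkyne branch (steps 7 and 8) is 2 steps.

Step 9 (key step). The most likely failure is insertion in the opposite sense, with the aryl-bearing carbon on rhodium, since an aryl group also favours the metal-bound position and the outcome of the aryl versus silyl contest is not established for this annulation. Other failure modes are loss of the silyl group from 17 by pivalate in the hot protic medium before insertion, decarbonylation of the crowded acyl rhodacycle, and direct anodic oxidation of the phenol. The fallback avoids any insertion regiochemistry by the deoxybenzoin route. It sets out from 13: an excess of [4-(methoxymethoxy)benzyl]magnesium chloride F1, made from the benzylic chloride and Mg, adds to the aldehyde and gives the benzylic carbinol F2. MnO2 oxidises it to the 2-hydroxydeoxybenzoin F3. Heating with N,N-dimethylformamide dimethyl acetal forms the enaminone, which closes ring C with loss of dimethylamine to the silyl-protected isoflavone F4. Bu4NF then removes the silyl ether and the route is rejoined at 19. Partial loss of the C2 silyl group during the electrolysis itself would be harmless, since it gives F4 as well.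

Step 3. Metalation may go to the doubly activated benzylic and allylic CH2 of the prenyl group instead of the ring, and BF3 may rearrange the oxirane to an aldehyde or attack an acetal before the aryllithium reacts. The fallback sets out from 5 and changes both the way the aryl metal is made and the way the oxirane is activated. N-Bromosuccinimide in MeCN at low temperature brominates the electron-rich ring to the aryl bromide F5. Magnesium insertion (Mg, LiCl, THF) gives the arylmagnesium bromide F6, which opens 6 at its CH2 carbon under CuI catalysis without a Lewis acid. The route is rejoined at 8.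

Step 6. The chelate may not discriminate well enough, so that both acetals are lost or the cleavage stalls; the silyl ether may also be partly cleaved. The fallback sets out from 12 and replaces selective deprotection by selective protection. ZnBr2 with propane-1-thiol removes both methoxymethyl groups within minutes and leaves the silyl ether, giving the dihydroxy aldehyde F7. MOMCl with K2CO3 in acetone then alkylates only the hydroxyl para to the formyl group, because the ortho hydroxyl is held in a hydrogen bond to the aldehyde. The route is rejoined at 13.

Step 11. Once O7 is free, the acid may add it across the neighbouring prenyl double bond and close a dihydropyran ring. The fallback sets out from 19 and avoids protic acid. Trimethylsilyl trifluoromethanesulfonate with 2,2'-bipyridyl in CH2Cl2 at 0 °C converts both aryl acetals into aryl silyl ethers and silylates the carbinol, giving the tris(trimethylsilyl) ether F8. This is hydrolysed with a catalytic amount of K2CO3 in MeOH/H2O at 0 °C, which rejoins the route at 20.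

## Further compounds

F1 | step 9 | [4-(methoxymethoxy)benzyl]magnesium chloride | COCOc1ccc(C[Mg]Cl)cc1
F2 | step 9 | 1-{3-[(2S)-2-(tert-butyldimethylsilyloxy)-3-methylbutyl]-6-hydroxy-2-methoxy-4-(methoxymethoxy)-5-(3-methylbut-2-enyl)phenyl}-2-[4-(methoxymethoxy)phenyl]ethanol (both epimers at the carbinol carbon) | COc1c(C[C@H](O[Si](C)(C)C(C)(C)C)C(C)C)c(OCOC)c(CC=C(C)C)c(O)c1C(O)Cc1ccc(OCOC)cc1
F3 | step 9 | 1-{3-[(2S)-2-(tert-butyldimethylsilyloxy)-3-methylbutyl]-6-hydroxy-2-methoxy-4-(methoxymethoxy)-5-(3-methylbut-2-enyl)phenyl}-2-[4-(methoxymethoxy)phenyl]ethanone | COc1c(C[C@H](O[Si](C)(C)C(C)(C)C)C(C)C)c(OCOC)c(CC=C(C)C)c(O)c1C(=O)Cc1ccc(OCOC)cc1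
F4 | step 9 | 6-[(2S)-2-(tert-butyldimethylsilyloxy)-3-methylbutyl]-5-methoxy-7-(methoxymethoxy)-3-[4-(methoxymethoxy)phenyl]-8-(3-methylbut-2-enyl)chromen-4-one | COc1c(C[C@H](O[Si](C)(C)C(C)(C)C)C(C)C)c(OCOC)c(CC=C(C)C)c2occ(-c3ccc(OCOC)cc3)c(=O)c12
F5 | step 3 | 2-bromo-1-methoxy-3,5-bis(methoxymethoxy)-4-(3-methylbut-2-enyl)benzene | COc1cc(OCOC)c(CC=C(C)C)c(OCOC)c1Br
F6 | step 3 | [6-methoxy-2,4-bis(methoxymethoxy)-3-(3-methylbut-2-enyl)phenyl]magnesium bromide | COc1cc(OCOC)c(CC=C(C)C)c(OCOC)c1[Mg]Br
F7 | step 6 | 3-[(2S)-2-(tert-butyldimethylsilyloxy)-3-methylbutyl]-4,6-dihydroxy-2-methoxy-5-(3-methylbut-2-enyl)benzaldehyde | COc1c(C[C@H](O[Si](C)(C)C(C)(C)C)C(C)C)c(O)c(CC=C(C)C)c(O)c1C=O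
F8 | step 11 | 5-methoxy-6-[(2S)-3-methyl-2-(trimethylsilyloxy)butyl]-8-(3-methylbut-2-enyl)-7-(trimethylsilyloxy)-3-[4-(trimethylsilyloxy)phenyl]chromen-4-one | COc1c(C[C@H](O[Si](C)(C)C)C(C)C)c(O[Si](C)(C)C)c(CC=C(C)C)c2occ(-c3ccc(O[Si](C)(C)C)cc3)c(=O)c12
A1 | alternative 1 | 2-bromo-1-methoxy-3,5-bis(methoxymethoxy)-4-(3-methylbut-2-enyl)benzene | COc1cc(OCOC)c(CC=C(C)C)c(OCOC)c1Br
A2 | alternative 1 | vinylboronic acid pinacol ester (4,4,5,5-tetramethyl-2-vinyl-1,3,2-dioxaborolane) | C=CB1OC(C)(C)C(C)(C)O1
A3 | alternative 1 | isopropyllithium | [Li]C(C)C
A4 | alternative 1 | (S)-2-{1-[6-methoxy-2,4-bis(methoxymethoxy)-3-(3-methylbut-2-enyl)phenyl]-3-methylbutan-2-yl}-4,4,5,5-tetramethyl-1,3,2-dioxaborolane | COc1cc(OCOC)c(CC=C(C)C)c(OCOC)c1C[C@H](B2OC(C)(C)C(C)(C)O2)C(C)C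
A5 | alternative 2 | 5-methoxy-7-(methoxymethoxy)-3-[4-(methoxymethoxy)phenyl]-6-(3-methylbut-2-enyl)-8-(trimethylsilyl)chromen-4-one | COc1c(CC=C(C)C)c(OCOC)c([Si](C)(C)C)c2occ(-c3ccc(OCOC)cc3)c(=O)c12
A6 | alternative 2 | 6-{[(2S)-3,3-dimethyloxiran-2-yl]methyl}-5-methoxy-7-(methoxymethoxy)-3-[4-(methoxymethoxy)phenyl]-8-(trimethylsilyl)chromen-4-one | COc1c(C[C@H]4C(C)(C)O4)c(OCOC)c([Si](C)(C)C)c2occ(-c3ccc(OCOC)cc3)c(=O)c12
A7 | alternative 3 | (2Z)-3-{3-acetoxy-4-[(2S)-2-acetoxy-3-methylbutyl]-2-bromo-5-methoxyphenoxy}-2-(4-acetoxyphenyl)prop-2-enoic acid | O=C(O)/C(c1ccc(OC(C)=O)cc1)=C\Oc1cc(OC)c(C[C@H](OC(C)=O)C(C)C)c(OC(C)=O)c1Br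
A8 | alternative 3 | 7-acetoxy-6-[(2S)-2-acetoxy-3-methylbutyl]-3-(4-acetoxyphenyl)-8-bromo-5-methoxychromen-4-one | COc1c(C[C@H](OC(C)=O)C(C)C)c(OC(C)=O)c(Br)c2occ(-c3ccc(OC(C)=O)cc3)c(=O)c12
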